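The trap in these flasks is the bench habit that a hotter flask gives more target in the same time. We test that habit on the earlier runs, then rank the new flasks at one fixed time.

| flask | starting material | second substrate | third substrate | solid reagent | temperature | remark | time |
|---|---|---|---|---|---|---|---|
| south | 0.15 M | 0.60 M | 0.060 M | 0.90 M | 75 °C | run made earlier |  |
| north-west | 0.22 M | 0.60 M | 0.060 M | 0.90 M | 110 °C | run made earlier |  |
| noon | 0.30 M | 0.600 M | 0.0600 M | 0.900 M | 120 °C |  | 50 min |
| summer | 0.30 M | 0.600 M | 0.0600 M | 0.900 M | 140 °C |  | 50 min |
| spring | 0.30 M | 0.600 M | 0.0600 M | 0.900 M | 100 °C |  | 50 min |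
| winter | 0.30 M | 0.600 M | 0.0600 M | 0.900 M | 80 °C |  | 50 min |

| run | time / min | target / % | starting material / % |
|---|---|---|---|
| south | 20.0 | 2.3 | 99.3 |
| south | 60.0 | 5.4 | 94.7 |
| south | 90.0 | 7.3 | 92.1 |
| south | 150 | 12.0 | 87.6 |
| south | 240 | 18.2 | 82.4 |
| south | 300 | 21.1 | 78.5 |
| north-west | 3.00 | 0.9 | 99.7 |
| north-west | 10.0 | 4.9 | 97.2 |
| north-west | 15.0 | 7.6 | 93.7 |
| north-west | 25.0 | 10.2 | 89.3 |
| north-west | 40.0 | 12.3 | 87.8 |
| north-west | 50.0 | 13.3 | 87.8 |

(standard deviation of a reading: 0.5 percentage points)

- solid reagent is a solid; its amount is given per volume of the solution
- at the start none of the solid reagent is in solution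

- the flask that comes out highest in amount of target, in percent of the starting material charged, or "all alike" when all lie within 1.5 percentage points (noon / summer / spring / winter / all alike)
- target at the end, in percent of the starting material charged, noon
- target at the end, in percent of the starting material charged, summer
- target at the end, in percent of the starting material charged, spring
- target at the end, in percent of the starting material charged, winter

Applied honestly, the habit uses opening slopes. Across its readings the south run gains 6.71 × 10⁻⁴ min⁻¹ of the charge, and the north-west run gains 0.00423 min⁻¹ up to its bend, which is faster. The border lies where slope times allowed time meets the level the run really reaches. For the north-west run over 50 min that ratio is 1.59, so the slope overshoots and the habit has stopped working. For the south run it is 0.159, and that run is still climbing at its last reading.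

What takes over we measure by the standing ratio, target divided by remaining starting material once the curve has bent over: 0.151 in the north-west run, as a reading. The south run has already reached 0.269 and is still climbing, so of these two runs, which differ in the charge of starting material as well as in temperature, the hotter has the lower ceiling and the steeper slope.

Interpolating the slopes, we reckon a reach of 12.5% for spring, close to the north-west level, and 4.37% for winter. Noon and summer are hotter than the north-west run, so we place them under its ceiling, and we put spring nearest the crossing of slope and ceiling.

The forecast also names spring, with 9.5% for noon, 6.5% for summer, 11% for spring and 4.5% for winter, a spring value below our reach. Its ground: “Deactivation therefore outruns reaction on heating, and the plateau falls as temperature rises.”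

The flasks give 10.5% for noon, 6.27% for summer, 13.7% for spring and 6.15% for winter, so spring comes out highest.

    starting material + coupling partner ⇌ target (K = 8.10 M⁻¹, k = 0.0279 M⁻¹ min⁻¹, Ea = 83.0 kJ mol⁻¹, ΔH = −37.0 kJ mol⁻¹)
    second substrate + coupling partner → second product (k = 6.09 × 10⁻⁴ M⁻¹ min⁻¹, Ea = 79.0 kJ mol⁻¹)
    third substrate + coupling partner → third product (k = 0.0570 M⁻¹ min⁻¹, Ea = 90.0 kJ mol⁻¹)
    solid reagent ⇌ coupling partner, rate k4*(cs4 - [coupling partner]) while solid is left; crystals form when [coupling partner] > cs4 (solubility = 0.0590 M, k = 0.169 min⁻¹)
    target → over-reaction product (k = 1.43 × 10⁻⁵ min⁻¹, Ea = 122 kJ mol⁻¹)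
    (constants at 80 °C)

Summer and winter end about level, but they are held differently, which is kinetic against thermodynamic control. Summer's standing ratio is 0.0679, below the north-west value. The main reason for summer's low target is the reverse step, target to starting material and coupling partner: without it summer reaches 67.8% instead of 6.27%. Winter shows 0.0655 at the asked time, held in part by the time allowed. By 500 min winter holds 29.2% target, a standing ratio of 0.412.

The runs are simulated for an exercise, and the scatter is random.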